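Numbering used throughout. Ring A: C1' (bridging O), C2' (OMe), C3' (Br), C4' (H), C5' (Br), C6' (Br). Ring B: C1 (OH), C2 (bridging O), C3 (H), C4 (Br), C5 (H), C6 (Br).

## The problem

Target 14 is an achiral pentabromodiphenyl ether in which both rings are catechol-derived, substituted as listed above. It has no stereocentre, so only position and chemoselectivity have to be controlled. Ring B is the easy half: its two bromines stand para and ortho to the free OH and can be put in by plain bromination of a phenol. Ring A is the hard half. C4', para to the ether oxygen, is bare, while C6', meta to OMe and crowded against the ether oxygen, is brominated; no order of electrophilic brominations of a 1,2-dioxygenated benzene should give this pattern. The ether oxygen is flanked by OMe and Br on ring A and by OH on ring B, so an aryl–oxygen coupling is hindered on both sides, and the C–Br bonds do not tolerate copper or palladium catalysis, organolithium reagents or reducing conditions. The two non-bridging oxygens must be told apart (methyl on ring A, hydrogen on ring B), although the two phenols of the fully brominated diol are flanked alike and should differ little in acidity. The feature that opens the problem is the chain HO–C1–C2–O–C1'–C2'(OMe). It is a 1,4-dioxine ring cut open at one bond, so joining the phenol oxygen to C2' gives a dibenzodioxine in which C2' is a ketal. The other four carbons of ring A, C3'(Br)–C4'(H)–C5'(Br)–C6'(Br), repeat C5–C4–C3–C2 of 2,3,5-tribromothiophene 7.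

## Retrosynthesis

**14 to 12.** The C4–Br and C6–Br bonds of ring B are cut. These are the only two bromines that stand ortho and para to a free OH, and the third such position (C2) is blocked by the ether oxygen. None of the ring A bromines could be added late, because the OMe is twisted out of conjugation and C6' is meta to it. The precursor 12 has an unsubstituted, symmetric catechol as ring B, which removes every regiochemical question on that ring. The forward reaction only has to stop after two bromines, passing through 13.

**12 to 11.** Here a bond is made rather than cut. The phenol oxygen is joined to C2' and a hydrogen is placed on C1', which gives the cis-fused dihydrodibenzodioxine ketal 11, an isomer of 12. The neighbouring option, cutting either aryl–oxygen bond of the bridge, would ask for a hindered coupling next to C–Br bonds. This move keeps both C–O bonds of ring B as they are in a catechol derivative. It also turns the OMe/OH distinction into a question of leaving-group ability. In the forward sense the ketal carbon must expel the aryloxide, not the methoxide, while C1' loses its hydrogen.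

**11 to 10 to 6 + 9.** In 11, ring A is a cyclohexadiene. The bonds C1'–C6' and C2'–C3' are cut as a retro [4+2] after a sulfonyl bridge is put back between C3' and C6' (10). Of the six ways to split ring A into a four-carbon and a two-carbon piece, only this one puts both oxygens on the two-carbon piece, where they raise its HOMO. It also puts all three bromines on the diene, where they lower its LUMO. It gives the ketene acetal 6 and the thiophene dioxide 9, two flat achiral molecules. Neither contains a diaryl ether or a hindered bond. The forward reaction must show the right orientation: C3–H of 6 to C2 of 9, and C2(OMe) of 6 to C5 of 9.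

**9 to 8 to 7.** The two S=O bonds are cut. The bromine pattern that is so hard to write onto a benzene is the pattern that exhaustive alpha- and beta-bromination gives on thiophene, and 7 is a commodity chemical. The forward reaction must oxidise an electron-poor sulfur twice and carry the reactive S-oxide 8 through quickly.

**6 to 5 to 4 to 3 to 2 to 1.** The C2=C3 double bond of 6 is traced to dehydrobromination of the bromo acetal 5. Compound 5 comes from bromomethoxylation of the enediol diether 4, and 4 from the trans dibromide 3 (through 2) of commercial 1,4-benzodioxane 1. All C–O bonds of the later diaryl ether are already present in 1 as ordinary alkyl aryl ether bonds. Only oxidation-level changes at two sp3 carbons are asked of the forward steps.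

## Roads not taken

**Alternative 1:** (the obvious one) The cut is the bond between the bridging oxygen and C2 of ring B.
- Forward: the phenoxide of 2,3,5-tribromo-6-methoxyphenol A1 displaces fluoride from 2-fluorobenzaldehyde A2 (SNAr) to give 2-(2,3,5-tribromo-6-methoxyphenoxy)benzaldehyde A3. Baeyer–Villiger (Dakin-type) oxidation and formate hydrolysis give 12, and step 7 finishes. Copper-mediated Ullmann and diaryliodonium couplings are variants of the same cut.
- The cut moves the whole difficulty into A1. Bromination of 2-methoxyphenol A4 fills the position para to OH first, the very position that must stay free, so A1 needs a blocking group or a formylation/oxidation detour of several steps before the coupling.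
- The phenoxide of A1 is flanked by Br and OMe and is made a poor nucleophile by three bromines. Metal catalysts would face three C–Br bonds.
- The chosen plan makes no aryl–oxygen bond at all and takes the ring A pattern from 7.

**Alternative 2:** The same bond, made as in the presumed biosynthesis.
- Forward: one-electron oxidation of a mixture of A1 and 2,4-dibromophenol A5. The oxygen-centred radical of A1 couples with the free ortho carbon of the radical of A5. This gives 2,4-dibromo-6-(2,3,5-tribromo-6-methoxyphenoxy)cyclohexa-2,4-dienone A6, which tautomerises to 14.
- Without an enzyme pocket the spin density at O, ortho-C and para-C of both radicals allows homo- and cross-coupling, C–C as well as C–O bond formation, and ipso attack with loss of bromine. Nothing in the substrates selects the one pairing needed.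
- The plan also still needs A1, so it saves one bond and none of the ring A problem.

**Alternative 3:** Ring B, not ring A, is built by cycloaddition (cuts C1–C6 and C2–C3).
- Forward: 3,5-dibromo-2H-pyran-2-one A7 reacts with the bis(trimethylsilyl) ketene acetal A8 of (2,3,5-tribromo-6-methoxyphenoxy)acetic acid in an inverse-demand Diels–Alder reaction. Extrusion of the lactone bridge as a gas and loss of silanol give the silyl ether of 14.
- The orientation would be well secured by the lactone polarity of A7.
- However, the step builds the ring that simple bromination provides anyway. A8 comes from A1, so the contra-electronic pattern of ring A remains to be solved by classical means, and the route is longer than the chosen one.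

Key step: step 6

Remark: 14 has no stereocentre. Compounds 2, 3, 5, 10 and 11 are racemic (one enantiomer is drawn where a configuration is given), and all their stereocentres are destroyed before 12.

## Steps

Step 1
Reactants: 1 2,3-dihydro-1,4-benzodioxine (1,4-benzodioxane)
Product: 3 (±)-trans-2,3-dibromo-2,3-dihydro-1,4-benzodioxine, via 2-bromo-2,3-dihydro-1,4-benzodioxine 2 (not isolated)
Conditions: NBS (2.1 equiv), AIBN (cat.), PhCF3, reflux
Reagents that add atoms: N-bromosuccinimide, O=C1CCC(=O)N1Br
Why: Wohl–Ziegler bromination; each O–CH2 group gives an oxygen-stabilised radical, the second bromine enters the other carbon anti to the first and should give the trans dibromide, and radical conditions leave the arene untouched.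

Step 2
Reactants: 3 (±)-trans-2,3-dibromo-2,3-dihydro-1,4-benzodioxine
Product: 4 1,4-benzodioxine
Conditions: NaI (2.5 equiv), acetone, reflux; aq. Na2S2O3 wash
Reagents that add atoms: none
Why: Iodide-induced reductive anti elimination of a vicinal dibromide, the standard entry to this enediol diether; no other group is present.

Step 3
Reactants: 4 1,4-benzodioxine
Product: 5 (±)-trans-2-bromo-3-methoxy-2,3-dihydro-1,4-benzodioxine
Conditions: NBS (1.0 equiv), MeOH (1.5 equiv), CH2Cl2, -40 to 0 °C
Reagents that add atoms: N-bromosuccinimide, O=C1CCC(=O)N1Br; methanol, CO
Why: Alkoxybromination of an enol ether; the C=C bond is far more nucleophilic than the arene, methanol opens the bromonium/oxocarbenium ion anti and sets the trans relation, and little methanol at low temperature is used because the product is an alpha-bromo ether.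

Step 4
Reactants: 5 (±)-trans-2-bromo-3-methoxy-2,3-dihydro-1,4-benzodioxine
Product: 6 2-methoxy-1,4-benzodioxine
Conditions: KOtBu (1.3 equiv), THF, -20 °C to rt; base-washed glassware, used without delay
Reagents that add atoms: none
Why: McElvain-type dehydrobromination of a beta-bromo acetal, the way 1,1,2-trialkoxyethenes are made from 1-halo-1,2,2-trialkoxyethanes; the acetal hydrogen on C3 is the only beta-hydrogen, and the alpha-bromo ether can epimerise through its oxocarbenium bromide ion pair so that the anti-periplanar cis isomer is within reach.

Step 5
Reactants: 7 2,3,5-tribromothiophene
Product: 9 2,3,5-tribromothiophene 1,1-dioxide, via 2,3,5-tribromothiophene 1-oxide 8 (not isolated)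
Conditions: urea·H2O2 (4 equiv), (CF3CO)2O (4 equiv), MeCN, 0 °C to rt
Reagents that add atoms: urea–hydrogen peroxide, NC(N)=O.OO (oxygen donor, acting as trifluoroperacetic acid, OOC(=O)C(F)(F)F)
Why: S-oxidation of an electron-poor thiophene with trifluoroperacetic acid, the method used for di- and tetrahalothiophene dioxides; the strong peracid takes 8 on to the sulfone quickly, and the two alpha-bromines should protect 9 from self-dimerisation.

Step 6
Reactants: 6 2-methoxy-1,4-benzodioxine; 9 2,3,5-tribromothiophene 1,1-dioxide
Product: 12 2-(2,3,5-tribromo-6-methoxyphenoxy)phenol, via sulfone-bridged cycloadduct 10 (not isolated), via cis-dihydrodibenzodioxine ketal 11 (not isolated)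
Conditions: 6 (1.3 equiv), 2,6-lutidine (0.2 equiv), 4 Å MS, PhMe, 25 to 70 °C, N2 sweep; then DBU (1.2 equiv), 25 °C; dilute HCl work-up
Reagents that add atoms: none
Why: The C=C bond of 6, its HOMO raised by three oxygens, adds suprafacially across C2 and C5 of the electron-poor diene 9 in an inverse-electron-demand Diels–Alder reaction, which closes ring A in one intermolecular [4+2] event by forming C1'–C6' and C2'–C3' and gives 10. Cheletropic loss of the sulfonyl bridge from the strained 7-thianorbornene dioxide 10 should be fast at this temperature and leaves the cis-fused cyclohexadiene 11, in which C2' is a ketal (OMe, O-aryl) and C1' carries the only ring A hydrogen on sp3 carbon. Removal of that allylic hydrogen by base (or ionisation of the ketal) with cleavage of the C2'–O(aryl) bond aromatises ring A and opens the dioxine ring, so that 11 isomerises to 12 with no atom lost. The closest known reactions are the annulation of tetrahalothiophene 1,1-dioxides with enol ethers, which lose SO2 and then the alcohol to give halobenzenes, and the 2-pyrone/ketene acetal synthesis of alkoxyarenes. The stereocentres of 10 and 11 follow from suprafacial addition to a cis alkene, are racemic and all vanish on aromatisation, so endo/exo selectivity does not matter. The first selectivity needed is the orientation: C3–H of 6, the nucleophilic carbon because two oxygens on C2 push towards it, must bond to C2 of 9; this is favoured because the inductive pull of the C3 bromine enlarges the LUMO coefficient at C2 and stabilises the charge building up on C3 and C5, because rehybridisation at C2 relieves the vicinal Br/Br compression, and because the fully substituted acetal carbon then meets C5, whose neighbour is only C4–H. The second is the direction of ketal cleavage: aryloxide is the better nucleofuge than methoxide by about five pK units and its departure leaves the methoxy-stabilised cation, so the oxygen that stays on ring A is the methylated one and the oxygen set free on ring B is the phenol.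

Step 7
Reactants: 12 2-(2,3,5-tribromo-6-methoxyphenoxy)phenol
Product: 14 2,4-dibromo-6-(2,3,5-tribromo-6-methoxyphenoxy)phenol, via 4-bromo-2-(2,3,5-tribromo-6-methoxyphenoxy)phenol 13 (not isolated)
Conditions: Br2 (2.05 equiv), AcOH, 15 °C to rt
Reagents that add atoms: bromine, BrBr
Why: Electrophilic aromatic bromination directed by the free phenol; C4 (para) and C6 (ortho) are the only open positions activated by OH, the third is held by the ether oxygen, and ring A is deactivated by three bromines with its single hydrogen buried between two of them.

## Compound list

1 | 2,3-dihydro-1,4-benzodioxine | C1COc2ccccc2O1 | starting material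
2 | (±)-2-bromo-2,3-dihydro-1,4-benzodioxine | Br[C@H]1COc2ccccc2O1 | intermediate (not isolated)
3 | (±)-trans-2,3-dibromo-2,3-dihydro-1,4-benzodioxine | Br[C@@H]1Oc2ccccc2O[C@H]1Br | intermediate
4 | 1,4-benzodioxine | C1=COc2ccccc2O1 | intermediate
5 | (±)-trans-2-bromo-3-methoxy-2,3-dihydro-1,4-benzodioxine | Br[C@@H]1Oc2ccccc2O[C@H]1OC | intermediate
6 | 2-methoxy-1,4-benzodioxine | COC1=COc2ccccc2O1 | intermediate
7 | 2,3,5-tribromothiophene | Brc1cc(Br)c(Br)s1 | starting material
8 | 2,3,5-tribromothiophene 1-oxide | O=S1C(Br)=CC(Br)=C1Br | intermediate (not isolated)
9 | 2,3,5-tribromothiophene 1,1-dioxide | O=S1(=O)C(Br)=CC(Br)=C1Br | intermediate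
10 | 1,2,4-tribromo-4a-methoxy-1,4,4a,10a-tetrahydro-1,4-epithiodibenzo[b,e][1,4]dioxine 11,11-dioxide (racemic, cis ring fusion, endo/exo not defined) | O=S1(=O)C2(Br)C(Br)=CC1(Br)C1(OC)Oc3ccccc3OC21 | intermediate (not isolated)
11 | (±)-cis-1,2,4-tribromo-4a-methoxy-4a,10a-dihydrodibenzo[b,e][1,4]dioxine | CO[C@@]12Oc3ccccc3O[C@@H]1C(Br)=C(Br)C=C2Br | intermediate (not isolated)
12 | 2-(2,3,5-tribromo-6-methoxyphenoxy)phenol | COc1c(Br)cc(Br)c(Br)c1Oc1ccccc1O | intermediate
13 | 4-bromo-2-(2,3,5-tribromo-6-methoxyphenoxy)phenol | COc1c(Br)cc(Br)c(Br)c1Oc1cc(Br)ccc1O | intermediate (not isolated)
14 | 2,4-dibromo-6-(2,3,5-tribromo-6-methoxyphenoxy)phenol | COc1c(Br)cc(Br)c(Br)c1Oc1cc(Br)cc(Br)c1O | target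

## Step count and least certain steps

Total steps: 7. Longest linear sequence: 6 (steps 1, 2, 3, 4, 6, 7). Step 5 is a one-step side branch.

**Step 6 (key step).**
- Most likely failure: poor orientational selectivity of the cycloaddition. Both diene termini carry bromine and differ only in their neighbours (C3–Br against C4–H), so the electronic bias is small and steric approach control could work against it.
- Next in likelihood: protonation of the ketene acetal by acid formed from the extruded gas and traces of water; addition–elimination at C3 of 9 instead of cycloaddition; and loss of methanol in place of aryloxide from the ketal, which would keep the dioxine ring closed.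
- Fallback (reversed polarity of the dienophile), from 9 back to 12:
  - Methoxyacetonitrile is taken by Pinner alcoholysis to 1,1,1,2-tetramethoxyethane F1.
  - Acid-catalysed exchange with catechol gives 2-methoxy-2-(methoxymethyl)-1,3-benzodioxole F2.
  - TMSOTf/iPr2NEt removes one methoxy group and a proton to give the five-membered ketene acetal 2-(methoxymethylidene)-1,3-benzodioxole F3.
  - In F3 the nucleophilic carbon is the one that bears OMe (the later C2'). A first bond to the less crowded C5 of 9, the orientation that would spoil the main route, therefore leads to the correct pattern.
  - The sequence passes through the sulfone-bridged spiro cycloadduct F4 and, after loss of the bridge, the spiro cyclohexadiene ketal F5. Its spiroketal opens with loss of aryloxide from C1' and of hydrogen from C2' to give 12.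

**Step 4.**
- Most likely failure: substitution outrunning elimination. In the trans adduct the only beta-hydrogen is cis to bromine, so an anti-periplanar E2 path needs prior epimerisation, while tert-butoxide can attack the alpha-bromo ether carbon directly.
- Hydrolysis or oligomerisation of the acid-sensitive product on isolation is the second concern.
- Fallback (syn instead of anti elimination), from 4 back to 6:
  - Methoxyselenenylation of 4 (PhSeBr, MeOH, CH2Cl2, -78 °C) gives (±)-trans-2-methoxy-3-(phenylselanyl)-2,3-dihydro-1,4-benzodioxine F6, in which the acetal hydrogen is cis to selenium, as a syn elimination demands.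
  - Oxidation (NaIO4, NaHCO3) gives the selenoxide F7.
  - Heating F7 with iPr2NH in toluene gives 6. This is the known selenoxide route from 2-(phenylselanyl) acetals to ketene acetals.

**Step 5.**
- Most likely failure: a sluggish first oxidation of the electron-poor sulfur, so that the S-oxide lingers and is lost by Diels–Alder self-dimerisation, or ring cleavage by the excess peracid.
- Fallback (oxidise first, brominate afterwards), from 7 back to 9:
  - Double alpha-selective bromine–lithium exchange of 7 (n-BuLi, 2 equiv, THF, -78 °C) and quenching with Me3SiCl give 3-bromo-2,5-bis(trimethylsilyl)thiophene F8.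
  - The more electron-rich sulfur of F8 is oxidised by mCPBA to 3-bromo-2,5-bis(trimethylsilyl)thiophene 1,1-dioxide F9.
  - Ipso-bromodesilylation of both silyl groups (Br2, AgBF4, CH2Cl2), as known for 2,5-disilylthiophene dioxides, gives 9.

**Step 3.**
- Most likely failure: methanolysis of the alpha-bromo ether as it forms, which carries the reaction on to the bis-acetal. Electrophilic bromination of the electron-rich arene is less likely.
- Fallback (substitution in place of addition, bypassing 4), from 3 back to 5:
  - Both bromides of 3 are replaced on purpose with NaOMe in MeOH to give 2,3-dimethoxy-2,3-dihydro-1,4-benzodioxine F10.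
  - One acetal methoxy group is then exchanged for bromide with Me3SiBr (1.0 equiv, CH2Cl2, -78 to 0 °C), the known acetal to alpha-bromo ether exchange.
  - The second exchange should be held back by the electron-withdrawing bromine next to it.

## Further compounds

F1 | step 6 | 1,1,1,2-tetramethoxyethane | COCC(OC)(OC)OC
F2 | step 6 | 2-methoxy-2-(methoxymethyl)-1,3-benzodioxole | COCC1(OC)Oc2ccccc2O1
F3 | step 6 | 2-(methoxymethylidene)-1,3-benzodioxole | COC=C1Oc2ccccc2O1
F4 | step 6 | sulfone-bridged spiro cycloadduct of F3 and 9 (racemic, endo/exo not defined) | O=S1(=O)C2(Br)C(Br)=CC1(Br)C(OC)C23Oc4ccccc4O3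
F5 | step 6 | (±)-2',3',5'-tribromo-6'-methoxyspiro[1,3-benzodioxole-2,1'-cyclohexa-2',4'-diene] | COC1C(Br)=CC(Br)=C(Br)C12Oc1ccccc1O2
F6 | step 4 | (±)-trans-2-methoxy-3-(phenylselanyl)-2,3-dihydro-1,4-benzodioxine | c1ccccc1[Se][C@@H]1Oc2ccccc2O[C@H]1OC
F7 | step 4 | (±)-trans-2-methoxy-3-(phenylseleninyl)-2,3-dihydro-1,4-benzodioxine | O=[Se](c1ccccc1)[C@@H]1Oc2ccccc2O[C@H]1OC
F8 | step 5 | 3-bromo-2,5-bis(trimethylsilyl)thiophene | C[Si](C)(C)c1cc(Br)c([Si](C)(C)C)s1
F9 | step 5 | 3-bromo-2,5-bis(trimethylsilyl)thiophene 1,1-dioxide | C[Si](C)(C)C1=CC(Br)=C([Si](C)(C)C)S1(=O)=O
F10 | step 3 | 2,3-dimethoxy-2,3-dihydro-1,4-benzodioxine (cis/trans mixture) | COC1Oc2ccccc2OC1OC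
A1 | alternative 1 | 2,3,5-tribromo-6-methoxyphenol | COc1c(Br)cc(Br)c(Br)c1O
A2 | alternative 1 | 2-fluorobenzaldehyde | O=Cc1ccccc1F
A3 | alternative 1 | 2-(2,3,5-tribromo-6-methoxyphenoxy)benzaldehyde | COc1c(Br)cc(Br)c(Br)c1Oc1ccccc1C=O
A4 | alternative 1 | 2-methoxyphenol | COc1ccccc1O
A5 | alternative 2 | 2,4-dibromophenol | Oc1ccc(Br)cc1Br
A6 | alternative 2 | (±)-2,4-dibromo-6-(2,3,5-tribromo-6-methoxyphenoxy)cyclohexa-2,4-dien-1-one | COc1c(Br)cc(Br)c(Br)c1OC1C=C(Br)C=C(Br)C1=O
A7 | alternative 3 | 3,5-dibromo-2H-pyran-2-one | O=C1OC=C(Br)C=C1Br
A8 | alternative 3 | 1,1-bis(trimethylsilyloxy)-2-(2,3,5-tribromo-6-methoxyphenoxy)ethene | COc1c(Br)cc(Br)c(Br)c1OC=C(O[Si](C)(C)C)O[Si](C)(C)C
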